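**Retrosynthetic overview**

1. Target 28 ⇐ hydroxy acid 26 by O-acetylation. The C7=C8 bond with its C17 methyl ⇐ a C8 ketone (enol triflate, Negishi methylation). The side chain C12–C16 ⇐ vinylogous Mukaiyama–Michael addition to the C9=C11 methylene ketone 16.
2. Enabling feature: ring B (C5–C6–C7–C8–C9–C10) is a cyclohexene whose C7=C8–CH3 unit is a masked C8 ketone. It is therefore the [4+2] adduct of a 2-alkoxydiene C7=C8(OEt)–C9=C10 and a C5=C6 dienophile. Ring A atoms C1–C4 (C3 oxygen, C4 gem-dimethyl) are the four-atom tether from C10 to C5, and the unsubstituted C6 can carry a traceless nitro group.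
3. Rings A and B ⇐ formed together from an acyclic chain by one intramolecular Diels–Alder reaction of nitro triene 12, which is generated in the flask by Stille coupling of iodoalkene 11.
4. 11 ⇐ alkyne carboalumination/iodination, vinyl cleavage and Henry condensation; C3 ⇐ CBS reduction of the reverse-prenyl ketone 3 made from pent-4-ynoic acid 1.

Key step: step 8

Remark: positions are numbered as in labdanes (C3 acetoxy carbon, C4 gem-dimethyl carbon, C5/C10 ring fusion, C17 the methyl on C8; α is the face of 5-H, β the face of the C10 methyl). Prenylmagnesium chloride, tributyl(1-ethoxyvinyl)stannane and dimethyl(methylidene)ammonium iodide are taken as purchased reagents.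

**Route**

Step 1
Reactants: 1 pent-4-ynoic acid
Product: 2 N-methoxy-N-methylpent-4-ynamide
Conditions: MeNHOMe·HCl, EDC·HCl, N-methylmorpholine, CH2Cl2, 0 °C → rt
Reagents that add atoms: N,O-dimethylhydroxylamine hydrochloride, CNOC.Cl
Why: Carbodiimide-mediated amide coupling should give the Weinreb amide cleanly; the alkyne is inert and no stereocentre is involved.

Step 2
Reactants: 2 N-methoxy-N-methylpent-4-ynamide
Product: 3 3,3-dimethyloct-1-en-7-yn-4-one
Conditions: (CH3)2C=CHCH2MgCl (2.2 equiv), THF, −78 → −40 °C; aq. NH4Cl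
Reagents that add atoms: 3-methylbut-2-en-1-ylmagnesium chloride, CC(C)=CC[Mg]Cl
Why: Weinreb ketone synthesis: the allylic Grignard reagent should add through its γ-carbon (cyclic SE2′ transition state), creating the quaternary C4 with both methyls and the vinyl group, while the chelated adduct prevents a second addition (one equivalent is consumed by the alkyne C–H).

Step 3
Reactants: 3 3,3-dimethyloct-1-en-7-yn-4-one
Product: 4 (4S)-3,3-dimethyloct-1-en-7-yn-4-ol
Conditions: (R)-2-methyl-CBS-oxazaborolidine [(R)-1-methyl-3,3-diphenyltetrahydro-1H,3H-pyrrolo[1,2-c][1,3,2]oxazaborole] (20 mol %), catecholborane, toluene, −40 °C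
Reagents that add atoms: none
Why: Corey–Bakshi–Shibata reduction: with the tertiary alkyl group as the large and the CH2 chain as the small substituent, the (R)-catalyst should deliver hydride to the face that gives the (S)-carbinol (the future C3), and catecholborane at low temperature leaves alkene and alkyne untouched.

Step 4
Reactants: 4 (4S)-3,3-dimethyloct-1-en-7-yn-4-ol
Product: 5 (4S)-4-(tert-butyldimethylsilyloxy)-3,3-dimethyloct-1-en-7-yne
Conditions: TBSOTf, 2,6-lutidine, CH2Cl2, 0 °C
Reagents that add atoms: tert-butyldimethylsilyl trifluoromethanesulfonate, CC(C)(C)[Si](C)(C)OS(=O)(=O)C(F)(F)F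
Why: Silyl ether formation with the silyl triflate should protect the hindered neopentylic C3 hydroxyl against the organometallic steps and against later oxa-Michael closure.

Step 5
Reactants: 5 (4S)-4-(tert-butyldimethylsilyloxy)-3,3-dimethyloct-1-en-7-yne
Product: 7 (1E,5S)-5-(tert-butyldimethylsilyloxy)-1-iodo-2,6,6-trimethylocta-1,7-diene, via alkenylalane 6 (not isolated)
Conditions: Me3Al, (C5H5)2ZrCl2 (25 mol %), CH2Cl2, 0 °C → rt; then iodine, THF, −30 °C
Reagents that add atoms: trimethylaluminium, C[Al](C)C; iodine, [I][I]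
Why: Negishi zirconium-catalysed carboalumination adds methyl and aluminium syn across the terminal alkyne with aluminium on the terminal carbon, and iodinolysis with retention should give the (E)-iodoalkene that fixes C1 anti to the future C8 on the C9=C10 bond; the hindered vinyl group does not react.

Step 6
Reactants: 7 (1E,5S)-5-(tert-butyldimethylsilyloxy)-1-iodo-2,6,6-trimethylocta-1,7-diene
Product: 8 (3S,6E)-3-(tert-butyldimethylsilyloxy)-7-iodo-2,2,6-trimethylhept-6-enal
Conditions: OsO4 (2 mol %), NaIO4, 2,6-lutidine, dioxane/H2O, rt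
Reagents that add atoms: sodium periodate (oxygen source through OsO4), [Na+].[O-]I(=O)(=O)=O
Why: Lemieux–Johnson oxidative cleavage: OsO4 should dihydroxylate the monosubstituted vinyl group in preference to the inductively deactivated trisubstituted iodoalkene, and NaIO4 cleaves the diol to the non-enolisable aldehyde (C5).

Step 7
Reactants: 8 (3S,6E)-3-(tert-butyldimethylsilyloxy)-7-iodo-2,2,6-trimethylhept-6-enal
Product: 11 (1E,4S,7E)-4-(tert-butyldimethylsilyloxy)-8-iodo-3,3,7-trimethyl-1-nitroocta-1,7-diene, via nitro alcohol 9 (not isolated), via nitro mesylate 10 (not isolated)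
Conditions: MeNO2, Et3N (cat.), rt; then MsCl, Et3N, CH2Cl2, 0 °C
Reagents that add atoms: nitromethane, C[N+](=O)[O-]
Why: Henry (nitroaldol) addition to the non-enolisable aldehyde followed by E1cB elimination of the mesylate should give the conjugated (E)-nitroalkene, the thermodynamically preferred geometry, which supplies C6.

Step 8
Reactants: 11 (1E,4S,7E)-4-(tert-butyldimethylsilyloxy)-8-iodo-3,3,7-trimethyl-1-nitroocta-1,7-diene
Product: 13 3β-(tert-butyldimethylsilyloxy)-8-ethoxy-6α-nitro-11,12,13,14,15,16,17-heptanorlabd-8-ene (trans-fused; 5α-H; 10β-CH3), via ethoxy triene 12 (not isolated)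
Conditions: tributyl(1-ethoxyvinyl)stannane, Pd(PPh3)4 (5 mol %), CuI (10 mol %), DMF, 45 °C; then 90 °C
Reagents that add atoms: tributyl(1-ethoxyvinyl)stannane, CCCC[Sn](CCCC)(CCCC)C(=C)OCC
Why: Stille coupling with retention at the (E)-iodoalkene should give the 2-ethoxy-1,3-diene 12 with C1 anti to C8, which then undergoes a concerted, asynchronous thermal intramolecular Diels–Alder reaction with the tethered (E)-nitroalkene. The closest known reaction types are the intramolecular Diels–Alder reactions of (E)-1-nitro-1,7,9-decatrienes to trans-decalins and the Diels–Alder reactions of 2-alkoxy- or 2-silyloxydienes made by Stille coupling or enol silylation. Ring A is closed by the C5–C10 bond as the six-membered tether ring in a chair-like arrangement (terminally tethered 1,7,9-decatriene mode), and ring B by the suprafacial [4+2] union itself (C6–C7 together with C5–C10). The trans C5/C10 ring fusion should follow stereospecifically from the (E)-nitroalkene reacting through the nitro-endo transition state (C4 exo) with C1 outside and the methyl inside on C10; C6 (nitro α, cis to 5-H) is set by the same endo rule and is deleted in step 9. The absolute sense at C5 and C10 is relayed from C3, whose silyloxy group should sit equatorial in the chair tether, and the C4 gem-dimethyl group favours the coiled reactive conformer. The step needs endo and facial selectivity: the first is secured by the nitro group and the exo placement of the bulky quaternary C4, the second only by C3, and any adduct from the C3-axial chair is a diastereomer that can be separated.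

Step 9
Reactants: 13 3β-(tert-butyldimethylsilyloxy)-8-ethoxy-6α-nitro-11,12,13,14,15,16,17-heptanorlabd-8-ene
Product: 16 3β-(tert-butyldimethylsilyloxy)-12,13,14,15,16,17-hexanorlabda-6,9(11)-dien-8-one, via Mannich base 14 (not isolated), via ammonium iodide 15 (not isolated)
Conditions: (CH2=NMe2)I (Eschenmoser's salt), CH2Cl2, rt; MeI, rt, then volatiles removed; DBU, CH2Cl2, 0 °C
Reagents that add atoms: dimethyl(methylidene)ammonium iodide, C=[N+](C)C.[I-]
Why: Mannich reaction of the enol ether at C9 (the oxocarbenium ion loses iodoethane), N-methylation, and base-induced Hofmann-type and E1cB eliminations of trimethylamine and of nitrite β to the C8 ketone should give the cross-conjugated dienone; the C6 and C9 stereocentres are destroyed, C5 and C10 are untouched.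

Step 10
Reactants: 17 3-methylbut-2-enoic acid, 18 2-(trimethylsilyl)ethanol
Product: 19 2-(trimethylsilyl)ethyl 3-methylbut-2-enoate
Conditions: DCC, 4-(dimethylamino)pyridine (cat.), CH2Cl2, 0 °C → rt
Reagents that add atoms: none
Why: Steglich esterification under neutral conditions should give the fluoride-labile 2-(trimethylsilyl)ethyl ester.

Step 11
Reactants: 19 2-(trimethylsilyl)ethyl 3-methylbut-2-enoate
Product: 20 trimethyl{[3-methyl-1-(2-(trimethylsilyl)ethoxy)buta-1,3-dien-1-yl]oxy}silane
Conditions: LiN(i-Pr)2, Me3SiCl (in situ quench), THF, −78 °C → rt; non-aqueous work-up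
Reagents that add atoms: chlorotrimethylsilane, C[Si](C)(C)Cl
Why: γ-Deprotonation of the senecioate and O-silylation (silyl dienolate formation) should give the vinylogous silyl ketene acetal, whose ketene acetal geometry is of no consequence.

Step 12
Reactants: 16 3β-(tert-butyldimethylsilyloxy)-12,13,14,15,16,17-hexanorlabda-6,9(11)-dien-8-one, 20 trimethyl{[3-methyl-1-(2-(trimethylsilyl)ethoxy)buta-1,3-dien-1-yl]oxy}silane
Product: 22 2-(trimethylsilyl)ethyl (13E)-3β-(tert-butyldimethylsilyloxy)-8-oxo-17-norlabda-6,13-dien-15-oate (9α-H), via silyl enol ether 21 (not isolated)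
Conditions: Me3SiOSO2CF3 (10 mol %), CH2Cl2, −78 °C; then 1 M HCl, THF, 0 °C
Reagents that add atoms: none
Why: Vinylogous Mukaiyama–Michael reaction: the dienolate should attack through its γ-carbon at the unhindered exocyclic C11 of the s-cis enone (not at C6), the (13E) geometry arises from the s-trans dienolate conformer, and hydrolytic protonation of the C8 silyl enol ether on the α-face (axial, anti to the C10 methyl) sets C9 with the side chain equatorial (β).

Step 13
Reactants: 22 2-(trimethylsilyl)ethyl (13E)-3β-(tert-butyldimethylsilyloxy)-8-oxo-17-norlabda-6,13-dien-15-oate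
Product: 24 2-(trimethylsilyl)ethyl (13E)-3β-(tert-butyldimethylsilyloxy)-8-(trifluoromethanesulfonyloxy)-17-norlabda-7,13-dien-15-oate, via lithium enolate 23 (not isolated)
Conditions: LiBH(s-Bu)3 (L-Selectride), THF, −78 °C; then PhNTf2, −78 → 0 °C
Reagents that add atoms: N-phenylbis(trifluoromethanesulfonimide), O=S(=O)(N(c1ccccc1)S(=O)(=O)C(F)(F)F)C(F)(F)F
Why: Conjugate reduction with enolate trapping: the bulky borohydride should add hydride to the β-unsubstituted terminus C6 of the cyclohexenone and so generate the C7=C8 enolate regiospecifically, which PhNTf2 converts to the enol triflate without touching C9 or the β,β-disubstituted enoate.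

Step 14
Reactants: 24 2-(trimethylsilyl)ethyl (13E)-3β-(tert-butyldimethylsilyloxy)-8-(trifluoromethanesulfonyloxy)-17-norlabda-7,13-dien-15-oate
Product: 25 2-(trimethylsilyl)ethyl (13E)-3β-(tert-butyldimethylsilyloxy)labda-7,13-dien-15-oate
Conditions: MeZnCl, Pd(PPh3)4 (5 mol %), THF, 50 °C
Reagents that add atoms: methylzinc chloride, C[Zn]Cl
Why: Negishi cross-coupling of the alkenyl triflate with MeZnCl should install C17 with the double bond fixed at C7=C8; ester and silyl ether are inert.

Step 15
Reactants: 25 2-(trimethylsilyl)ethyl (13E)-3β-(tert-butyldimethylsilyloxy)labda-7,13-dien-15-oate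
Product: 26 (13E)-3β-hydroxylabda-7,13-dien-15-oic acid
Conditions: Bu4NF, THF, 50 °C; then 1 M HCl
Reagents that add atoms: none
Why: Fluoride-induced desilylation should remove the C3 silyl ether and cleave the 2-(trimethylsilyl)ethyl ester by β-elimination (loss of ethene), leaving all stereocentres and both alkenes untouched.

Step 16
Reactants: 26 (13E)-3β-hydroxylabda-7,13-dien-15-oic acid
Product: 28 (13E)-3β-acetoxylabda-7,13-dien-15-oic acid, via mixed anhydride 27 (not isolated)
Conditions: Ac2O, pyridine, 4-(dimethylamino)pyridine (cat.), CH2Cl2, rt; then H2O/THF, NaHCO3; dilute HCl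
Reagents that add atoms: acetic anhydride, CC(=O)OC(C)=O
Why: Nucleophile-catalysed O-acetylation of the equatorial 3β-hydroxyl proceeds with retention, and the mixed carboxylic anhydride formed at C15 should be hydrolysed selectively during the aqueous bicarbonate work-up.

**Compound list**

1 | pent-4-ynoic acid | C#CCCC(=O)O | starting material
2 | N-methoxy-N-methylpent-4-ynamide | C#CCCC(=O)N(C)OC | intermediate
3 | 3,3-dimethyloct-1-en-7-yn-4-one | C#CCCC(=O)C(C)(C)C=C | intermediate
4 | (4S)-3,3-dimethyloct-1-en-7-yn-4-ol | C#CCC[C@H](O)C(C)(C)C=C | intermediate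
5 | (4S)-4-(tert-butyldimethylsilyloxy)-3,3-dimethyloct-1-en-7-yne | C#CCC[C@H](O[Si](C)(C)C(C)(C)C)C(C)(C)C=C | intermediate
6 | [(1E,5S)-5-(tert-butyldimethylsilyloxy)-2,6,6-trimethylocta-1,7-dien-1-yl]dimethylalane (not isolated) | C[Al](C)/C=C(\C)CC[C@H](O[Si](C)(C)C(C)(C)C)C(C)(C)C=C | intermediate
7 | (1E,5S)-5-(tert-butyldimethylsilyloxy)-1-iodo-2,6,6-trimethylocta-1,7-diene | I/C=C(\C)CC[C@H](O[Si](C)(C)C(C)(C)C)C(C)(C)C=C | intermediate
8 | (3S,6E)-3-(tert-butyldimethylsilyloxy)-7-iodo-2,2,6-trimethylhept-6-enal | O=CC(C)(C)[C@@H](O[Si](C)(C)C(C)(C)C)CC/C(C)=C/I | intermediate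
9 | (4S,7E)-4-(tert-butyldimethylsilyloxy)-8-iodo-3,3,7-trimethyl-1-nitrooct-7-en-2-ol, both C2 epimers (not isolated) | [O-][N+](=O)CC(O)C(C)(C)[C@@H](O[Si](C)(C)C(C)(C)C)CC/C(C)=C/I | intermediate
10 | methanesulfonate of 9, both C2 epimers (not isolated) | CS(=O)(=O)OC(C[N+](=O)[O-])C(C)(C)[C@@H](O[Si](C)(C)C(C)(C)C)CC/C(C)=C/I | intermediate
11 | (1E,4S,7E)-4-(tert-butyldimethylsilyloxy)-8-iodo-3,3,7-trimethyl-1-nitroocta-1,7-diene | [O-][N+](=O)/C=C/C(C)(C)[C@@H](O[Si](C)(C)C(C)(C)C)CC/C(C)=C/I | intermediate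
12 | (1E,4S,7E)-4-(tert-butyldimethylsilyloxy)-9-ethoxy-3,3,7-trimethyl-1-nitrodeca-1,7,9-triene (not isolated) | [O-][N+](=O)/C=C/C(C)(C)[C@@H](O[Si](C)(C)C(C)(C)C)CC/C(C)=C/C(=C)OCC | intermediate
13 | 3β-(tert-butyldimethylsilyloxy)-8-ethoxy-6α-nitro-11,12,13,14,15,16,17-heptanorlabd-8-ene (5α-H, 10β-CH3) | CC(C)(C)[Si](C)(C)O[C@H]1CC[C@]2(C)C=C(OCC)C[C@H]([N+](=O)[O-])[C@H]2C1(C)C | intermediate
14 | 3β-(tert-butyldimethylsilyloxy)-11-(dimethylamino)-6α-nitro-12,13,14,15,16,17-hexanorlabdan-8-one, C11 drawn on the α-face of C9 (attack anti to the C10 methyl; not isolated) | CC(C)(C)[Si](C)(C)O[C@H]1CC[C@]2(C)[C@H](CN(C)C)C(=O)C[C@H]([N+](=O)[O-])[C@H]2C1(C)C | intermediate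
15 | N-methyl ammonium iodide of 14 (not isolated) | CC(C)(C)[Si](C)(C)O[C@H]1CC[C@]2(C)[C@H](C[N+](C)(C)C)C(=O)C[C@H]([N+](=O)[O-])[C@H]2C1(C)C.[I-] | intermediate
16 | 3β-(tert-butyldimethylsilyloxy)-12,13,14,15,16,17-hexanorlabda-6,9(11)-dien-8-one | CC(C)(C)[Si](C)(C)O[C@H]1CC[C@]2(C)C(=C)C(=O)C=C[C@H]2C1(C)C | intermediate
17 | 3-methylbut-2-enoic acid | CC(C)=CC(=O)O | starting material
18 | 2-(trimethylsilyl)ethanol | C[Si](C)(C)CCO | starting material
19 | 2-(trimethylsilyl)ethyl 3-methylbut-2-enoate | CC(C)=CC(=O)OCC[Si](C)(C)C | intermediate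
20 | trimethyl{[3-methyl-1-(2-(trimethylsilyl)ethoxy)buta-1,3-dien-1-yl]oxy}silane (ketene acetal geometry undefined) | C=C(C)C=C(OCC[Si](C)(C)C)O[Si](C)(C)C | intermediate
21 | 2-(trimethylsilyl)ethyl (13E)-3β-(tert-butyldimethylsilyloxy)-8-(trimethylsilyloxy)-17-norlabda-6,8,13-trien-15-oate (not isolated) | CC(C)(C)[Si](C)(C)O[C@H]1CC[C@]2(C)C(CC/C(C)=C/C(=O)OCC[Si](C)(C)C)=C(O[Si](C)(C)C)C=C[C@H]2C1(C)C | intermediate
22 | 2-(trimethylsilyl)ethyl (13E)-3β-(tert-butyldimethylsilyloxy)-8-oxo-17-norlabda-6,13-dien-15-oate (9α-H) | CC(C)(C)[Si](C)(C)O[C@H]1CC[C@]2(C)[C@@H](CC/C(C)=C/C(=O)OCC[Si](C)(C)C)C(=O)C=C[C@H]2C1(C)C | intermediate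
23 | lithium C7=C8 enolate from conjugate reduction of 22 (not isolated) | CC(C)(C)[Si](C)(C)O[C@H]1CC[C@]2(C)[C@@H](CC/C(C)=C/C(=O)OCC[Si](C)(C)C)C([O-])=CC[C@H]2C1(C)C.[Li+] | intermediate
24 | 2-(trimethylsilyl)ethyl (13E)-3β-(tert-butyldimethylsilyloxy)-8-(trifluoromethanesulfonyloxy)-17-norlabda-7,13-dien-15-oate | CC(C)(C)[Si](C)(C)O[C@H]1CC[C@]2(C)[C@@H](CC/C(C)=C/C(=O)OCC[Si](C)(C)C)C(OS(=O)(=O)C(F)(F)F)=CC[C@H]2C1(C)C | intermediate
25 | 2-(trimethylsilyl)ethyl (13E)-3β-(tert-butyldimethylsilyloxy)labda-7,13-dien-15-oate | CC(C)(C)[Si](C)(C)O[C@H]1CC[C@]2(C)[C@@H](CC/C(C)=C/C(=O)OCC[Si](C)(C)C)C(C)=CC[C@H]2C1(C)C | intermediate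
26 | (13E)-3β-hydroxylabda-7,13-dien-15-oic acid | O[C@H]1CC[C@]2(C)[C@@H](CC/C(C)=C/C(=O)O)C(C)=CC[C@H]2C1(C)C | intermediate
27 | acetic (13E)-3β-acetoxylabda-7,13-dien-15-oic anhydride (not isolated) | CC(=O)O[C@H]1CC[C@]2(C)[C@@H](CC/C(C)=C/C(=O)OC(C)=O)C(C)=CC[C@H]2C1(C)C | intermediate
28 | (13E)-3β-acetoxylabda-7,13-dien-15-oic acid | CC(=O)O[C@H]1CC[C@]2(C)[C@@H](CC/C(C)=C/C(=O)O)C(C)=CC[C@H]2C1(C)C | target

**Step count and risks**

Total step count: 16. Longest linear sequence: 14 steps (steps 1–9 and 12–16).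

Steps most likely to fail:

1. Step 8. The nitroalkene may be consumed by palladium-, phosphine- or tin-mediated side reactions before the coupling. The ethoxydiene may hydrolyse or undergo a 1,5-hydrogen shift faster than it cyclises, because the inside methyl on C10 slows the cycloaddition. The C3 silyloxy group, flanked by the C4 gem-dimethyl group, may also discriminate the two chair tethers only weakly; the minor adduct would be a separable diastereomer, so enantiopurity is not at stake. Fallback (diene by enol silylation instead of cross-coupling; it does not address the facial bias): from 7, iodine–lithium exchange with t-BuLi gives the vinyllithium F1, which is acylated with N-methoxy-N-methylacetamide to the enone F2. Radical nitration of the terminal vinyl group (AgNO2, 2,2,6,6-tetramethylpiperidine N-oxyl) gives the nitro enone F3. Kinetic enol silylation (TBSOTf, Et3N) gives the cross-conjugated silyl dienol ether F4, which cyclises on warming to the bicyclic silyl enol ether F5. F5 reacts with (CH2=NMe2)I to give Mannich base 14, where the route is rejoined.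

2. Step 12. The dienolate may attack through its α-carbon, the (13Z)-olefin may form in part, or addition may compete at C6. Fallback (two-carbon-shorter nucleophile, then olefin metathesis): from 16, Hosomi–Sakurai addition of trimethyl(2-methylallyl)silane with TiCl4 gives the 9β-(3-methylbut-3-enyl) enone F6. Cross-metathesis of its 1,1-disubstituted alkene with 2-(trimethylsilyl)ethyl acrylate (second-generation Hoveyda–Grubbs catalyst, RuCl2(H2IMes)(=CH-C6H4-2-O-i-Pr)) returns 22.

3. Step 13. The hindered carbonyl may undergo 1,2-reduction, or proton transfer within the enolate may scramble its position before triflation. Fallback (saturate first, then kinetic deprotonation): from 22, hydrogenation of the C6=C7 bond with RhCl(PPh3)3 and H2 gives the saturated ketone F7. Deprotonation at the less hindered C7 with KN(SiMe3)2 at −78 °C gives the potassium enolate F8, which PhNTf2 converts to 24.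

**Further compounds**

F1 | step 8 | [(1E,5S)-5-(tert-butyldimethylsilyloxy)-2,6,6-trimethylocta-1,7-dien-1-yl]lithium | [Li]/C=C(\C)CC[C@H](O[Si](C)(C)C(C)(C)C)C(C)(C)C=C
F2 | step 8 | (3E,7S)-7-(tert-butyldimethylsilyloxy)-4,8,8-trimethyldeca-3,9-dien-2-one | CC(=O)/C=C(\C)CC[C@H](O[Si](C)(C)C(C)(C)C)C(C)(C)C=C
F3 | step 8 | (3E,7S,9E)-7-(tert-butyldimethylsilyloxy)-4,8,8-trimethyl-10-nitrodeca-3,9-dien-2-one | CC(=O)/C=C(\C)CC[C@H](O[Si](C)(C)C(C)(C)C)C(C)(C)/C=C/[N+](=O)[O-]
F4 | step 8 | (3E,7S,9E)-2,7-bis(tert-butyldimethylsilyloxy)-4,8,8-trimethyl-10-nitrodeca-1,3,9-triene | C=C(O[Si](C)(C)C(C)(C)C)/C=C(\C)CC[C@H](O[Si](C)(C)C(C)(C)C)C(C)(C)/C=C/[N+](=O)[O-]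
F5 | step 8 | 3β,8-bis(tert-butyldimethylsilyloxy)-6α-nitro-11,12,13,14,15,16,17-heptanorlabd-8-ene | CC(C)(C)[Si](C)(C)O[C@H]1CC[C@]2(C)C=C(O[Si](C)(C)C(C)(C)C)C[C@H]([N+](=O)[O-])[C@H]2C1(C)C
F6 | step 12 | 3β-(tert-butyldimethylsilyloxy)-15,17-dinorlabda-6,13-dien-8-one (9α-H) | CC(C)(C)[Si](C)(C)O[C@H]1CC[C@]2(C)[C@@H](CCC(C)=C)C(=O)C=C[C@H]2C1(C)C
F7 | step 13 | 2-(trimethylsilyl)ethyl (13E)-3β-(tert-butyldimethylsilyloxy)-8-oxo-17-norlabd-13-en-15-oate | CC(C)(C)[Si](C)(C)O[C@H]1CC[C@]2(C)[C@@H](CC/C(C)=C/C(=O)OCC[Si](C)(C)C)C(=O)CC[C@H]2C1(C)C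
F8 | step 13 | potassium C7=C8 enolate of F7 | CC(C)(C)[Si](C)(C)O[C@H]1CC[C@]2(C)[C@@H](CC/C(C)=C/C(=O)OCC[Si](C)(C)C)C([O-])=CC[C@H]2C1(C)C.[K+]
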